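**Retrosynthetic overview**
- The strategy rests on the central benzene ring, whose six carbons alternate between O-bearing carbons (C1, C3, C5, all C–OH) and carbons bearing C or Br (C4 and C6 benzyl, C2 Br).
- That ring is disconnected into cyclobutenone 12 (supplying C–OH, C–H, C–OEt and C–benzyl) and siloxyalkyne 19 (supplying C–OSi and C–benzyl). The alkyne is inserted between C1 and C2 of the cyclobutenone, forming the C(OH)–C(benzyl) and C(OSi)–C(H) ring bonds.
- Both partners come from 2,3-dibromo-4,5-dimethoxybenzaldehyde 3 (two steps from 5-bromovanillin): 12 via the propanoic acid, its ketene and ethoxyacetylene; 19 via the 3-arylpropyne and its ynolate.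
- The central ring is the only ring formed; the two bromoveratryl rings are carried in intact. After the annulation: desilylation, bromination of the single ring C–H, and cleavage of all five alkyl ethers.
- Remark: vidalol B has no stereogenic element, so no enantiocontrol is needed; 12 is used as the racemate because its one stereocentre is erased in the key step.

Key step: step 10

Step 1
Reactants: 1 5-bromovanillin (3-bromo-4-hydroxy-5-methoxybenzaldehyde)
Product: 2 5,6-dibromovanillin (2,3-dibromo-4-hydroxy-5-methoxybenzaldehyde)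
Conditions: Br2 (1.1 equiv), Fe powder (cat.), NaOAc, AcOH, rt
Reagents that add atoms: bromine, BrBr
Why: Electrophilic aromatic bromination: of the two free positions the one para to the methoxy group (next to the existing bromine) is the more activated, so the 2,3-dibromo pattern should result.

Step 2
Reactants: 2 5,6-dibromovanillin
Product: 3 2,3-dibromo-4,5-dimethoxybenzaldehyde
Conditions: MeI, K2CO3, DMF, rt
Reagents that add atoms: iodomethane, CI
Why: Williamson O-methylation of the phenoxide (SN2 on MeI); the aldehyde and the aryl bromides are inert to K2CO3.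

Step 3
Reactants: 3 2,3-dibromo-4,5-dimethoxybenzaldehyde; 4 Meldrum's acid (2,2-dimethyl-1,3-dioxane-4,6-dione)
Product: 8 3-(2,3-dibromo-4,5-dimethoxyphenyl)propanoic acid, via arylidene Meldrum's acid 5 (not isolated), via benzyl Meldrum's acid 6 (not isolated), via benzylmalonic acid 7 (not isolated)
Conditions: HCO2H–Et3N (5:2), 100 °C; then aq HCl
Reagents that add atoms: none
Why: One-pot reductive Knoevenagel: condensation with Meldrum's acid, conjugate hydride transfer from formate, then hydrolysis and decarboxylation give the homologated acid without H2 or a metal, so both aryl bromides should survive.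

Step 4
Reactants: 8 3-(2,3-dibromo-4,5-dimethoxyphenyl)propanoic acid
Product: 9 3-(2,3-dibromo-4,5-dimethoxyphenyl)propanoyl chloride
Conditions: (COCl)2, DMF (cat.), CH2Cl2, 0 °C → rt; concentrated and used crude
Reagents that add atoms: oxalyl chloride, O=C(Cl)C(Cl)=O
Why: Acid chloride formation through the catalytic Vilsmeier chloroiminium species; the by-products are gases, so the crude chloride can be used directly.

Step 5
Reactants: 9 3-(2,3-dibromo-4,5-dimethoxyphenyl)propanoyl chloride; 10 ethoxyacetylene (ethoxyethyne)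
Product: 12 4-(2,3-dibromo-4,5-dimethoxybenzyl)-3-ethoxycyclobut-2-en-1-one (racemic), via arylmethylketene 11 (not isolated)
Conditions: 10 (3 equiv), Et3N (1.2 equiv, slow addition), CH2Cl2, 0 °C → rt
Reagents that add atoms: none
Why: Dehydrochlorination gives the monoalkylketene, which the electron-rich ynol ether traps in a thermal [2+2] cycloaddition (ketene carbonyl carbon to the unsubstituted alkyne carbon), the known route to 4-alkyl-3-ethoxycyclobutenones; excess alkyne and slow addition of base are meant to hold back ketene dimerisation.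

Step 6
Reactants: 3 2,3-dibromo-4,5-dimethoxybenzaldehyde
Product: 13 (2,3-dibromo-4,5-dimethoxyphenyl)methanol
Conditions: NaBH4, MeOH–THF, 0 °C
Reagents that add atoms: none
Why: Chemoselective hydride reduction of the aldehyde; aryl bromides are untouched by NaBH4.

Step 7
Reactants: 13 (2,3-dibromo-4,5-dimethoxyphenyl)methanol
Product: 14 2,3-dibromo-1-(bromomethyl)-4,5-dimethoxybenzene
Conditions: PBr3, CH2Cl2, 0 °C → rt
Reagents that add atoms: phosphorus tribromide, BrP(Br)Br
Why: Conversion of the benzylic alcohol to the bromide through its phosphite ester; the methyl ethers and aryl bromides are inert.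

Step 8
Reactants: 14 2,3-dibromo-1-(bromomethyl)-4,5-dimethoxybenzene; 15 ethynylmagnesium bromide
Product: 16 3-(2,3-dibromo-4,5-dimethoxyphenyl)prop-1-yne
Conditions: 15 (3 equiv, THF), CuBr (10 mol%), THF, 60 °C
Reagents that add atoms: none
Why: Copper-catalysed sp–sp3 coupling of an alkynyl Grignard reagent with a benzylic bromide; the aryl bromides do not react under these conditions and the excess of 15 suppresses a second benzylation of the product acetylide.

Step 9
Reactants: 16 3-(2,3-dibromo-4,5-dimethoxyphenyl)prop-1-yne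
Product: 19 {[3-(2,3-dibromo-4,5-dimethoxyphenyl)prop-1-yn-1-yl]oxy}tri(propan-2-yl)silane, via lithium acetylide 17 (not isolated), via lithium ynolate 18 (not isolated)
Conditions: LiHMDS, THF, −78 °C; t-BuOOLi (from t-BuOOH + LiHMDS), −78 → 0 °C; TIPSCl, −78 °C → rt
Reagents that add atoms: tert-butyl hydroperoxide, CC(C)(C)OO; triisopropylsilyl chloride, CC(C)[Si](Cl)(C(C)C)C(C)C
Why: Oxidation of the lithium acetylide by lithium tert-butyl peroxide gives the ynolate, which a bulky silyl chloride silylates on oxygen (known route to silyl ynol ethers); the amide base, used in place of an alkyllithium, avoids bromine–lithium exchange on the ring.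

Step 10
Reactants: 12 4-(2,3-dibromo-4,5-dimethoxybenzyl)-3-ethoxycyclobut-2-en-1-one (racemic); 19 {[3-(2,3-dibromo-4,5-dimethoxyphenyl)prop-1-yn-1-yl]oxy}tri(propan-2-yl)silane
Product: 24 2,6-bis(2,3-dibromo-4,5-dimethoxybenzyl)-3-ethoxy-5-(triisopropylsilyloxy)phenol, via vinylketene 20 (not isolated), via 4-vinylcyclobutenone 21 (not isolated), via dienylketene 22 (not isolated), via cyclohexadienone 23 (not isolated)
Conditions: 12 (1.3 equiv), PhMe (0.5 M), sealed tube, 110 °C then 145 °C
Reagents that add atoms: none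
Why: Proposed new method: heating should open 12 by conrotatory 4π cleavage of its C1–C4 bond (benzyl rotating outward, which also keeps its CH2 out of reach of the ketene for a 1,5-H shift) to vinylketene 20, whose electrophilic carbonyl carbon joins the nucleophilic, benzyl-bearing carbon of 19 in a [2+2] cycloaddition that makes the C(OH)–C(benzyl) and C(OSi)–C(H) ring bonds of the final arene (21). Vinylcyclobutenone 21 opens again (4π) to dienylketene 22, and the only new ring is closed by thermal disrotatory 6π electrocyclisation of the ketene carbon onto the benzyl-bearing diene terminus (23), after which enolisation gives the phenol. The closest known reaction is the Danheiser benzannulation of 3-alkyl and 2,3-dialkyl cyclobutenones with triisopropylsiloxyalkynes; what is new is the 3-alkoxy-4-alkyl cyclobutenone, a vinylogous ester whose first ring opening should need more heat but is not blocked, since alkoxy-substituted cyclobutenones derived from squarates open thermally in the same way. No stereocentre is created and the one in racemic 12 is lost on aromatisation. The selectivity needed is the regiochemistry of the [2+2], secured by the O-polarised alkyne (the carbon remote from OSi is the nucleophile), which places OH between the two benzyl groups and leaves OSi and OEt flanking the single ring C–H.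

Step 11
Reactants: 24 2,6-bis(2,3-dibromo-4,5-dimethoxybenzyl)-3-ethoxy-5-(triisopropylsilyloxy)phenol
Product: 25 2,4-bis(2,3-dibromo-4,5-dimethoxybenzyl)-5-ethoxybenzene-1,3-diol
Conditions: TBAF, AcOH, THF, 0 °C
Reagents that add atoms: none
Why: Fluoride-induced cleavage of the aryl silyl ether, buffered with acetic acid so that the electron-rich resorcinol is not held as a free phenoxide open to air oxidation.

Step 12
Reactants: 25 2,4-bis(2,3-dibromo-4,5-dimethoxybenzyl)-5-ethoxybenzene-1,3-diol
Product: 26 4-bromo-2,6-bis(2,3-dibromo-4,5-dimethoxybenzyl)-5-ethoxybenzene-1,3-diol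
Conditions: NBS (1.0 equiv), CH2Cl2, −78 → 0 °C, dark
Reagents that add atoms: N-bromosuccinimide, O=C1CCC(=O)N1Br
Why: Electrophilic aromatic bromination at the only C–H of the phloroglucinol-type ring, which is activated by two hydroxyls and the ethoxy group and should react far faster than the lone C–H of each dibrominated veratryl ring when one equivalent of NBS is used cold.

Step 13
Reactants: 26 4-bromo-2,6-bis(2,3-dibromo-4,5-dimethoxybenzyl)-5-ethoxybenzene-1,3-diol
Product: 27 vidalol B [2-bromo-4,6-bis(2,3-dibromo-4,5-dihydroxybenzyl)benzene-1,3,5-triol]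
Conditions: BBr3 (12 equiv), CH2Cl2, −78 °C → rt; then ice–water
Reagents that add atoms: none
Why: Lewis-acid cleavage of the four methyl ethers and the ethyl ether by BBr3 (bromide attack at the O-alkyl carbon), a standard endgame for bromophenols that leaves aryl–Br and diarylmethane C–C bonds intact; hydrolysis of the aryl borates should release the heptaphenol.

**Compound list**
1 | 5-bromovanillin (3-bromo-4-hydroxy-5-methoxybenzaldehyde) | COc1cc(C=O)cc(Br)c1O | starting material
2 | 2,3-dibromo-4-hydroxy-5-methoxybenzaldehyde | COc1cc(C=O)c(Br)c(Br)c1O | intermediate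
3 | 2,3-dibromo-4,5-dimethoxybenzaldehyde | COc1cc(C=O)c(Br)c(Br)c1OC | intermediate
4 | Meldrum's acid (2,2-dimethyl-1,3-dioxane-4,6-dione) | CC1(C)OC(=O)CC(=O)O1 | starting material
5 | 5-(2,3-dibromo-4,5-dimethoxybenzylidene)-2,2-dimethyl-1,3-dioxane-4,6-dione | CC1(C)OC(=O)C(=Cc2cc(OC)c(OC)c(Br)c2Br)C(=O)O1 | intermediate
6 | 5-(2,3-dibromo-4,5-dimethoxybenzyl)-2,2-dimethyl-1,3-dioxane-4,6-dione | CC1(C)OC(=O)C(Cc2cc(OC)c(OC)c(Br)c2Br)C(=O)O1 | intermediate
7 | 2-(2,3-dibromo-4,5-dimethoxybenzyl)malonic acid | OC(=O)C(Cc1cc(OC)c(OC)c(Br)c1Br)C(=O)O | intermediate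
8 | 3-(2,3-dibromo-4,5-dimethoxyphenyl)propanoic acid | OC(=O)CCc1cc(OC)c(OC)c(Br)c1Br | intermediate
9 | 3-(2,3-dibromo-4,5-dimethoxyphenyl)propanoyl chloride | ClC(=O)CCc1cc(OC)c(OC)c(Br)c1Br | intermediate
10 | ethoxyacetylene (ethoxyethyne) | C#COCC | starting material
11 | 3-(2,3-dibromo-4,5-dimethoxyphenyl)prop-1-en-1-one (arylmethylketene) | O=C=CCc1cc(OC)c(OC)c(Br)c1Br | intermediate
12 | 4-(2,3-dibromo-4,5-dimethoxybenzyl)-3-ethoxycyclobut-2-en-1-one (racemic) | CCOC1=CC(=O)C1Cc1cc(OC)c(OC)c(Br)c1Br | intermediate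
13 | (2,3-dibromo-4,5-dimethoxyphenyl)methanol | OCc1cc(OC)c(OC)c(Br)c1Br | intermediate
14 | 2,3-dibromo-1-(bromomethyl)-4,5-dimethoxybenzene | BrCc1cc(OC)c(OC)c(Br)c1Br | intermediate
15 | ethynylmagnesium bromide | C#C[Mg]Br | starting material
16 | 3-(2,3-dibromo-4,5-dimethoxyphenyl)prop-1-yne | C#CCc1cc(OC)c(OC)c(Br)c1Br | intermediate
17 | lithium 3-(2,3-dibromo-4,5-dimethoxyphenyl)prop-1-yn-1-ide | [Li+].[C-]#CCc1cc(OC)c(OC)c(Br)c1Br | intermediate
18 | lithium 3-(2,3-dibromo-4,5-dimethoxyphenyl)prop-1-yn-1-olate | [Li+].[O-]C#CCc1cc(OC)c(OC)c(Br)c1Br | intermediate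
19 | {[3-(2,3-dibromo-4,5-dimethoxyphenyl)prop-1-yn-1-yl]oxy}tri(propan-2-yl)silane | CC(C)[Si](C(C)C)(C(C)C)OC#CCc1cc(OC)c(OC)c(Br)c1Br | intermediate
20 | (Z)-5-(2,3-dibromo-4,5-dimethoxyphenyl)-3-ethoxypenta-1,3-dien-1-one (benzyl trans to the ketene carbon) | O=C=C/C(OCC)=C/Cc1cc(OC)c(OC)c(Br)c1Br | intermediate
21 | 2-(2,3-dibromo-4,5-dimethoxybenzyl)-4-[(Z)-3-(2,3-dibromo-4,5-dimethoxyphenyl)-1-ethoxyprop-1-en-1-yl]-3-(triisopropylsilyloxy)cyclobut-2-en-1-one (racemic) | O=C1C(Cc2cc(OC)c(OC)c(Br)c2Br)=C(O[Si](C(C)C)(C(C)C)C(C)C)C1/C(OCC)=C/Cc3cc(OC)c(OC)c(Br)c3Br | intermediate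
22 | (3E,5Z)-2-(2,3-dibromo-4,5-dimethoxybenzyl)-7-(2,3-dibromo-4,5-dimethoxyphenyl)-5-ethoxy-3-(triisopropylsilyloxy)hepta-1,3,5-trien-1-one | O=C=C(Cc1cc(OC)c(OC)c(Br)c1Br)/C(O[Si](C(C)C)(C(C)C)C(C)C)=C\C(OCC)=C\Cc2cc(OC)c(OC)c(Br)c2Br | intermediate
23 | 2,6-bis(2,3-dibromo-4,5-dimethoxybenzyl)-5-ethoxy-3-(triisopropylsilyloxy)cyclohexa-2,4-dien-1-one (racemic) | O=C1C(Cc2cc(OC)c(OC)c(Br)c2Br)=C(O[Si](C(C)C)(C(C)C)C(C)C)C=C(OCC)C1Cc3cc(OC)c(OC)c(Br)c3Br | intermediate
24 | 2,6-bis(2,3-dibromo-4,5-dimethoxybenzyl)-3-ethoxy-5-(triisopropylsilyloxy)phenol | CCOc1cc(O[Si](C(C)C)(C(C)C)C(C)C)c(Cc2cc(OC)c(OC)c(Br)c2Br)c(O)c1Cc1cc(OC)c(OC)c(Br)c1Br | intermediate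
25 | 2,4-bis(2,3-dibromo-4,5-dimethoxybenzyl)-5-ethoxybenzene-1,3-diol | CCOc1cc(O)c(Cc2cc(OC)c(OC)c(Br)c2Br)c(O)c1Cc1cc(OC)c(OC)c(Br)c1Br | intermediate
26 | 4-bromo-2,6-bis(2,3-dibromo-4,5-dimethoxybenzyl)-5-ethoxybenzene-1,3-diol | CCOc1c(Br)c(O)c(Cc2cc(OC)c(OC)c(Br)c2Br)c(O)c1Cc1cc(OC)c(OC)c(Br)c1Br | intermediate
27 | vidalol B, 2-bromo-4,6-bis(2,3-dibromo-4,5-dihydroxybenzyl)benzene-1,3,5-triol (achiral) | Oc1cc(Cc2c(O)c(Br)c(O)c(Cc3cc(O)c(O)c(Br)c3Br)c2O)c(Br)c(Br)c1O | target

**Step count**
Total: 13 steps. Longest linear sequence: 10 steps (1, 2, 6, 7, 8, 9, 10, 11, 12, 13).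

**Steps most likely to fail**

Step 10 (proposed new method). The vinylogous-ester stabilisation of 12 may push the first ring opening to temperatures at which the siloxyalkyne degrades. The vinylketene, once formed, may also be lost to dimerisation or to acylation of the phenol product before the hindered alkyne intercepts it. The fallback uses known chemistry and buys the central ring instead of building it. It sets out from benzyl alcohol 13. Two-fold Friedel–Crafts benzylation of commercial 2-bromo-1,3,5-trimethoxybenzene (COc1cc(OC)c(Br)c(OC)c1) with 13 (2.2 equiv; TfOH cat., HFIP–CH2Cl2, rt) should give 2-bromo-4,6-bis(2,3-dibromo-4,5-dimethoxybenzyl)-1,3,5-trimethoxybenzene F1. The bromine blocks the third nucleophilic position, so only the two equivalent free carbons can be benzylated. Exhaustive demethylation of F1 with BBr3 (CH2Cl2, −78 °C → rt) comes back to the route at the target 27.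

Step 9. The doubly activated CH2 may isomerise from propargyl to allene during acetylide formation. Oxygen transfer from the peroxide may stall, or the ynolate may be silylated on carbon or the silyl ynol ether hydrolysed on isolation. The fallback replaces the silyl ynol ether by an ethyl ynol ether, which needs no ynolate, and sets out from benzyl bromide 14. Ethoxyacetylene 10 is deprotonated with n-BuLi (THF, −78 °C; fully consumed before 14 is added, so no bromine–lithium exchange) to lithium ethoxyacetylide F2. Alkylation of F2 by 14 (THF–DMPU, −78 °C → rt) should give 3-(2,3-dibromo-4,5-dimethoxyphenyl)-1-ethoxyprop-1-yne F3. Annulation of F3 with cyclobutenone 12 is the alkoxyalkyne variant of the same cascade. It would be run with 300 nm irradiation at rt to open 12 and then at 80 °C, to stay below the retro-ene loss of ethylene from the ethyl ynol ether. It should pass through vinylketene 20, the 4-vinylcyclobutenone F4, the dienylketene F5 and the cyclohexadienone F6 to 2,6-bis(2,3-dibromo-4,5-dimethoxybenzyl)-3,5-diethoxyphenol F7. NBS (1 equiv, CH2Cl2, −78 °C) should brominate its single ring C–H to 4-bromo-2,6-bis(2,3-dibromo-4,5-dimethoxybenzyl)-3,5-diethoxyphenol F8. BBr3 cleavage of the two ethyl and four methyl ethers of F8 comes back to the route at 27.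

Step 5. The monoalkylketene may dimerise, or be acylated through its ammonium enolate, faster than the ynol ether traps it. The product, with its acidic C4–H, may also be degraded by the amine. The fallback uses a more electrophilic alkyl(chloro)ketene, so that trapping outruns self-condensation, and removes the chlorine afterwards; it sets out from benzyl bromide 14. Alkylation of diethyl chloromalonate (CCOC(=O)C(Cl)C(=O)OCC; K2CO3, DMF, rt) with 14 should give diethyl 2-chloro-2-(2,3-dibromo-4,5-dimethoxybenzyl)malonate F9. Hydrolysis and decarboxylation (aq HCl–AcOH, reflux) proceed through 2-chloro-2-(2,3-dibromo-4,5-dimethoxybenzyl)malonic acid F10 to racemic 2-chloro-3-(2,3-dibromo-4,5-dimethoxyphenyl)propanoic acid F11. Oxalyl chloride with catalytic DMF converts F11 into 2-chloro-3-(2,3-dibromo-4,5-dimethoxyphenyl)propanoyl chloride F12. Et3N in the presence of excess 10 generates the chloro(arylmethyl)ketene F13, whose [2+2] cycloaddition should give racemic 4-chloro-4-(2,3-dibromo-4,5-dimethoxybenzyl)-3-ethoxycyclobut-2-en-1-one F14. Reductive dechlorination of F14 (Zn, AcOH, rt) comes back to the route at 12.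

**Further compounds**
F1 | step 10 | 2-bromo-4,6-bis(2,3-dibromo-4,5-dimethoxybenzyl)-1,3,5-trimethoxybenzene | COc1c(Br)c(OC)c(Cc2cc(OC)c(OC)c(Br)c2Br)c(OC)c1Cc1cc(OC)c(OC)c(Br)c1Br
F2 | step 9 | lithium ethoxyacetylide | [Li+].[C-]#COCC
F3 | step 9 | 3-(2,3-dibromo-4,5-dimethoxyphenyl)-1-ethoxyprop-1-yne | CCOC#CCc1cc(OC)c(OC)c(Br)c1Br
F4 | step 9 | 2-(2,3-dibromo-4,5-dimethoxybenzyl)-4-[(Z)-3-(2,3-dibromo-4,5-dimethoxyphenyl)-1-ethoxyprop-1-en-1-yl]-3-ethoxycyclobut-2-en-1-one (racemic) | O=C1C(Cc2cc(OC)c(OC)c(Br)c2Br)=C(OCC)C1/C(OCC)=C/Cc3cc(OC)c(OC)c(Br)c3Br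
F5 | step 9 | (3E,5Z)-2-(2,3-dibromo-4,5-dimethoxybenzyl)-7-(2,3-dibromo-4,5-dimethoxyphenyl)-3,5-diethoxyhepta-1,3,5-trien-1-one | O=C=C(Cc1cc(OC)c(OC)c(Br)c1Br)/C(OCC)=C\C(OCC)=C\Cc2cc(OC)c(OC)c(Br)c2Br
F6 | step 9 | 2,6-bis(2,3-dibromo-4,5-dimethoxybenzyl)-3,5-diethoxycyclohexa-2,4-dien-1-one (racemic) | O=C1C(Cc2cc(OC)c(OC)c(Br)c2Br)=C(OCC)C=C(OCC)C1Cc3cc(OC)c(OC)c(Br)c3Br
F7 | step 9 | 2,6-bis(2,3-dibromo-4,5-dimethoxybenzyl)-3,5-diethoxyphenol | CCOc1cc(OCC)c(Cc2cc(OC)c(OC)c(Br)c2Br)c(O)c1Cc1cc(OC)c(OC)c(Br)c1Br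
F8 | step 9 | 4-bromo-2,6-bis(2,3-dibromo-4,5-dimethoxybenzyl)-3,5-diethoxyphenol | CCOc1c(Br)c(OCC)c(Cc2cc(OC)c(OC)c(Br)c2Br)c(O)c1Cc1cc(OC)c(OC)c(Br)c1Br
F9 | step 5 | diethyl 2-chloro-2-(2,3-dibromo-4,5-dimethoxybenzyl)malonate | CCOC(=O)C(Cl)(Cc1cc(OC)c(OC)c(Br)c1Br)C(=O)OCC
F10 | step 5 | 2-chloro-2-(2,3-dibromo-4,5-dimethoxybenzyl)malonic acid | OC(=O)C(Cl)(Cc1cc(OC)c(OC)c(Br)c1Br)C(=O)O
F11 | step 5 | 2-chloro-3-(2,3-dibromo-4,5-dimethoxyphenyl)propanoic acid (racemic) | OC(=O)C(Cl)Cc1cc(OC)c(OC)c(Br)c1Br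
F12 | step 5 | 2-chloro-3-(2,3-dibromo-4,5-dimethoxyphenyl)propanoyl chloride (racemic) | ClC(=O)C(Cl)Cc1cc(OC)c(OC)c(Br)c1Br
F13 | step 5 | 2-chloro-3-(2,3-dibromo-4,5-dimethoxyphenyl)prop-1-en-1-one (chloroketene) | O=C=C(Cl)Cc1cc(OC)c(OC)c(Br)c1Br
F14 | step 5 | 4-chloro-4-(2,3-dibromo-4,5-dimethoxybenzyl)-3-ethoxycyclobut-2-en-1-one (racemic) | CCOC1=CC(=O)C1(Cl)Cc1cc(OC)c(OC)c(Br)c1Br
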